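**Plan**

- Numbering of each half: C1 (OH), C2 (acetyl), C3 (methyl), C4, C4a, C5, C6, C7 (aryl–aryl carbon), C8 (OH), C8a; ring A holds C1–C4, ring B holds C5–C8.
- Enabling feature: C8 is a carbon at the carboxylic acid oxidation level bonded to C8a. Once C7–C8 and C7'–C8' are opened, C5, C6, C7, C7', C6', C5' form a hexa-1,5-diene whose central CH2–CH2 bond is the biaryl bond and whose allylic positions are C7 and C7'.
- Retrosynthesis: acetyl back to ester and C1–OH to C1–OMe; cut C7–C8 and C7'–C8' (both rings B); cut C5=C6 and C5'=C6' (two-fold Wittig with a four-carbon bis-phosphonium salt); cut ring A into a 3-oxoglutarate and acetylacetone.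
- Forward order: ring A by condensation (step 1), adjustment to the aldehyde (steps 2–4), chain joined at both ends (step 5), both rings B closed in one flask (step 6), ester to acetyl and O-demethylation (steps 7–9).
- Stereochemistry: the target has no stereocentre and no fixed axis. The only stereo-elements on the way are the two Z alkenes from the salt-free Wittig reaction, and they vanish on aromatization.

Key step: step 6

Remark: binaphthalene compounds are named with the half numbering defined above (not lowest locants), so that each atom keeps its label along the route.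
Assumption: rotation about C7–C7' is taken as free at room temperature (one hydroxyl and one hydrogen flank the axis on each ring), so no axial configuration has to be set.

**Route**

Step 1
Reactants: 1 dimethyl 3-oxopentanedioate; 2 pentane-2,4-dione (acetylacetone)
Product: 3 dimethyl 2-hydroxy-4,6-dimethylbenzene-1,3-dicarboxylate
Conditions: NaOMe (1.1 equiv), MeOH, 0 °C to reflux; then aq. HCl
Reagents that add atoms: none
Why: A base-mediated double Knoevenagel-type aldol condensation joins each activated methylene of 1 to one carbonyl of 2, and loss of two molecules of water with enolization of the former oxoglutarate ketone gives the aromatic 2-hydroxyisophthalate, a long-established benzannulation of 3-oxoglutarates with 1,3-diketones.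

Step 2
Reactants: 3 dimethyl 2-hydroxy-4,6-dimethylbenzene-1,3-dicarboxylate
Product: 4 dimethyl 2-methoxy-4,6-dimethylbenzene-1,3-dicarboxylate
Conditions: MeI, K2CO3, DMF, 50 °C
Reagents that add atoms: iodomethane, SMILES CI
Why: Williamson O-methylation of the acidic, doubly ester-flanked phenol should proceed through its potassium phenoxide in DMF, where the internal hydrogen bond that slows alkylation is broken.

Step 3
Reactants: 4 dimethyl 2-methoxy-4,6-dimethylbenzene-1,3-dicarboxylate
Product: 5 dimethyl 4-(bromomethyl)-2-methoxy-6-methylbenzene-1,3-dicarboxylate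
Conditions: NBS (0.9 equiv), AIBN (cat.), PhCF3, 85 °C
Reagents that add atoms: N-bromosuccinimide, SMILES O=C1CCC(=O)N1Br
Why: Wohl–Ziegler radical bromination is confined to the benzylic positions, the two methyl groups are equivalent by symmetry so only one monobromide can form, and a slight deficit of NBS limits dibromination while unreacted 4 is recycled.

Step 4
Reactants: 5 dimethyl 4-(bromomethyl)-2-methoxy-6-methylbenzene-1,3-dicarboxylate
Product: 6 dimethyl 4-formyl-2-methoxy-6-methylbenzene-1,3-dicarboxylate
Conditions: N-methylmorpholine N-oxide (4 equiv), 4 Å molecular sieves, MeCN, rt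
Reagents that add atoms: N-methylmorpholine N-oxide, SMILES C[N+]1([O-])CCOCC1
Why: This is the amine N-oxide variant of the Kornblum oxidation (SN2 attack of the N-oxide oxygen on the benzylic bromide, then elimination of N-methylmorpholine), and it runs at room temperature, which avoids the heat that would let the ortho ester lactonize to a phthalide.

Step 5
Reactants: 6 dimethyl 4-formyl-2-methoxy-6-methylbenzene-1,3-dicarboxylate (2 equiv); 7 butane-1,4-diylbis(triphenylphosphonium) dibromide
Product: 9 tetramethyl 4,4'-[(1Z,5Z)-hexa-1,5-diene-1,6-diyl]bis(2-methoxy-6-methylbenzene-1,3-dicarboxylate), via butane-1,4-diylidenebis(triphenylphosphorane) 8 (not isolated)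
Conditions: NaN(SiMe3)2 (2.05 equiv), THF, −78 to 0 °C; then 6, −78 °C to rt; chromatography on AgNO3-impregnated silica if geometric isomers need removal
Reagents that add atoms: none
Why: Double deprotonation gives the non-stabilized bis-ylide 8, whose salt-free Wittig reaction with the aryl aldehyde passes through the kinetically favoured cis-oxaphosphetane and should therefore give mainly the Z alkene at each end, while the hindered esters do not compete with the aldehyde at low temperature.

Step 6
Reactants: 9 tetramethyl 4,4'-[(1Z,5Z)-hexa-1,5-diene-1,6-diyl]bis(2-methoxy-6-methylbenzene-1,3-dicarboxylate)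
Product: 13 dimethyl 8,8'-dihydroxy-1,1'-dimethoxy-3,3'-dimethyl-7,7'-binaphthalene-2,2'-dicarboxylate, via monocyclised 2H-naphthalen-1-one 10 (not isolated), via monocyclised lithium naphtholate 11 (not isolated), via naphtholate ketone tautomer 12 (not isolated)
Conditions: slow addition of 9 to LiN(iPr)2 (6 equiv), THF (final 0.01 M), −78 °C, then 0 °C to rt; degassed 1 M HCl
Reagents that add atoms: none
Why: The amide base removes an allylic C7–H to give a pentadienyl-type anion delocalized through C5 into ring A and its ortho (C8) and para (C2) ester groups; the C7 terminus adds to the C8 ester carbonyl and methoxide leaves (Dieckmann-type acylation, 6-exo-trig), giving ketone 10, which still bears a hydrogen at C7 and is deprotonated at once to naphtholate 11, and the same sequence at C7' through 12 closes the second ring B, again 6-exo-trig. The closest known reaction type is the base-mediated annulation of ortho-allyl benzamides and benzoates to 1-naphthols, which runs through the same delocalized anion, reached here from the conjugated alkene isomer, together with the lateral deprotonation and Claisen chemistry of ortho-toluates. No stereocentre is created, since C7 of 10 and C7' of 12 are transient and are erased by aromatization. The step needs deprotonation at C7 and C7' in preference to the C3 methyl groups, and this is secured because the C7 anion is the more extended one, the anions exchange protons through the diisopropylamine present, and only the C7 anion has an irreversible exit into the naphtholate. Attack through C7 and not C5, and on the C8 ester and not the C2 ester, follows from ring size and reach, the Z geometry from step 5 holding C7 next to C8. Slow addition to excess base at high dilution should suppress intermolecular Claisen condensation and covers the two equivalents of methanol released and the two naphtholates formed.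

Step 7
Reactants: 13 dimethyl 8,8'-dihydroxy-1,1'-dimethoxy-3,3'-dimethyl-7,7'-binaphthalene-2,2'-dicarboxylate
Product: 14 8,8'-dihydroxy-1,1'-dimethoxy-3,3'-dimethyl-7,7'-binaphthalene-2,2'-dicarboxylic acid
Conditions: KOH (excess), DMSO/H2O, 90 °C, under argon; then 1 M HCl
Reagents that add atoms: potassium hydroxide, SMILES [K+].[OH-]
Why: Saponification by acyl–oxygen cleavage of the doubly ortho-substituted ester needs the poorly solvated hydroxide available in aqueous DMSO, and under argon the naphtholates and the aryl methyl ethers should be inert to it.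

Step 8
Reactants: 14 8,8'-dihydroxy-1,1'-dimethoxy-3,3'-dimethyl-7,7'-binaphthalene-2,2'-dicarboxylic acid
Product: 16 1,1'-(8,8'-dihydroxy-1,1'-dimethoxy-3,3'-dimethyl-7,7'-binaphthalene-2,2'-diyl)di(ethan-1-one), via hexalithium bis(gem-diolate) 15 (not isolated)
Conditions: MeLi (10 equiv), THF, 0 °C to rt; reaction mixture added to cold 1 M HCl
Reagents that add atoms: methyllithium, SMILES [Li]C
Why: Excess methyllithium first forms the tetralithium salt and then adds once to each carboxylate to give the gem-diolate 15, which cannot expel oxide and releases the methyl ketone only on acidic work-up (the classical organolithium synthesis of ketones from carboxylic acids), the two ortho substituents further guarding against a second addition.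

Step 9
Reactants: 16 1,1'-(8,8'-dihydroxy-1,1'-dimethoxy-3,3'-dimethyl-7,7'-binaphthalene-2,2'-diyl)di(ethan-1-one)
Product: 17 stypandrol, 1,1'-(1,1',8,8'-tetrahydroxy-3,3'-dimethyl-7,7'-binaphthalene-2,2'-diyl)di(ethan-1-one)
Conditions: BBr3 (4 equiv), CH2Cl2, −78 to 0 °C; then H2O
Reagents that add atoms: none
Why: Lewis acid ether cleavage, in which boron tribromide binds the C1 methoxy oxygen held between the C2 acetyl and the C8 hydroxyl and bromide removes the methyl group by SN2, should leave the ketones untouched at low temperature.

**Compound list**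

1 | dimethyl 3-oxopentanedioate | COC(=O)CC(=O)CC(=O)OC | starting material
2 | pentane-2,4-dione (acetylacetone) | CC(=O)CC(C)=O | starting material
3 | dimethyl 2-hydroxy-4,6-dimethylbenzene-1,3-dicarboxylate | COC(=O)c1c(C)cc(C)c(C(=O)OC)c1O | intermediate
4 | dimethyl 2-methoxy-4,6-dimethylbenzene-1,3-dicarboxylate | COC(=O)c1c(C)cc(C)c(C(=O)OC)c1OC | intermediate
5 | dimethyl 4-(bromomethyl)-2-methoxy-6-methylbenzene-1,3-dicarboxylate | COC(=O)c1c(C)cc(CBr)c(C(=O)OC)c1OC | intermediate
6 | dimethyl 4-formyl-2-methoxy-6-methylbenzene-1,3-dicarboxylate | COC(=O)c1c(C)cc(C=O)c(C(=O)OC)c1OC | intermediate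
7 | butane-1,4-diylbis(triphenylphosphonium) dibromide | [Br-].[Br-].c1ccc([P+](CCCC[P+](c2ccccc2)(c2ccccc2)c2ccccc2)(c2ccccc2)c2ccccc2)cc1 | starting material
8 | butane-1,4-diylidenebis(triphenylphosphorane) | c1ccc(P(=CCCC=P(c2ccccc2)(c2ccccc2)c2ccccc2)(c2ccccc2)c2ccccc2)cc1 | intermediate
9 | tetramethyl 4,4'-[(1Z,5Z)-hexa-1,5-diene-1,6-diyl]bis(2-methoxy-6-methylbenzene-1,3-dicarboxylate) | COC(=O)c1c(C)cc(/C=C\CC/C=C\c2cc(C)c(C(=O)OC)c(OC)c2C(=O)OC)c(C(=O)OC)c1OC | intermediate
10 | methyl 1-methoxy-7-{(2Z)-3-[3-methoxy-2,4-bis(methoxycarbonyl)-5-methylphenyl]prop-2-en-1-yl}-3-methyl-8-oxo-7,8-dihydronaphthalene-2-carboxylate (racemic at C7) | COC(=O)c1c(C)cc2C=CC(C/C=C\c3cc(C)c(C(=O)OC)c(OC)c3C(=O)OC)C(=O)c2c1OC | intermediate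
11 | lithium salt of methyl 8-hydroxy-1-methoxy-7-{(2Z)-3-[3-methoxy-2,4-bis(methoxycarbonyl)-5-methylphenyl]prop-2-en-1-yl}-3-methylnaphthalene-2-carboxylate | COC(=O)c1c(C)cc2ccc(C/C=C\c3cc(C)c(C(=O)OC)c(OC)c3C(=O)OC)c([O-])c2c1OC.[Li+] | intermediate
12 | lithium salt of dimethyl 8-hydroxy-1,1'-dimethoxy-3,3'-dimethyl-8'-oxo-7',8'-dihydro-7,7'-binaphthalene-2,2'-dicarboxylate (racemic at C7') | COC(=O)c1c(C)cc2ccc(C3C=Cc4cc(C)c(C(=O)OC)c(OC)c4C3=O)c([O-])c2c1OC.[Li+] | intermediate
13 | dimethyl 8,8'-dihydroxy-1,1'-dimethoxy-3,3'-dimethyl-7,7'-binaphthalene-2,2'-dicarboxylate | COC(=O)c1c(C)cc2ccc(-c3ccc4cc(C)c(C(=O)OC)c(OC)c4c3O)c(O)c2c1OC | intermediate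
14 | 8,8'-dihydroxy-1,1'-dimethoxy-3,3'-dimethyl-7,7'-binaphthalene-2,2'-dicarboxylic acid | OC(=O)c1c(C)cc2ccc(-c3ccc4cc(C)c(C(=O)O)c(OC)c4c3O)c(O)c2c1OC | intermediate
15 | hexalithium 2,2'-bis(1,1-dioxidoethyl)-1,1'-dimethoxy-3,3'-dimethyl-7,7'-binaphthalene-8,8'-diolate | CC([O-])([O-])c1c(C)cc2ccc(-c3ccc4cc(C)c(C(C)([O-])[O-])c(OC)c4c3[O-])c([O-])c2c1OC.[Li+].[Li+].[Li+].[Li+].[Li+].[Li+] | intermediate
16 | 1,1'-(8,8'-dihydroxy-1,1'-dimethoxy-3,3'-dimethyl-7,7'-binaphthalene-2,2'-diyl)di(ethan-1-one) | CC(=O)c1c(C)cc2ccc(-c3ccc4cc(C)c(C(C)=O)c(OC)c4c3O)c(O)c2c1OC | intermediate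
17 | stypandrol | CC(=O)c1c(C)cc2ccc(-c3ccc4cc(C)c(C(C)=O)c(O)c4c3O)c(O)c2c1O | target

**Count and risks**

Total steps: 9. Longest linear sequence: 9 steps (1 and 2 to 17); 7 enters at step 5.

Step 6. What may go wrong: once the first ring is closed, the remaining C7'–H sits next to an electron-rich naphtholate and may be removed too slowly. Lateral deprotonation at the C3 methyl groups, Claisen condensation between molecules and arrest at the stage of 11 could then take over. Alkene ends of E geometry carried over from step 5 that do not rotate in the anion would stall in the same way. Fallback (sets out from 5, returns at 13): ring closure and biaryl formation are separated. Stille coupling of 5 with tributyl(vinyl)stannane (Pd(PPh3)4, toluene, 90 °C) should give dimethyl 2-methoxy-6-methyl-4-(prop-2-en-1-yl)benzene-1,3-dicarboxylate F1, whose doubly activated benzylic C5–H2 is the most acidic site. LiN(iPr)2 in THF should then close a single ring B by the established ortho-allyl benzoate annulation to give methyl 8-hydroxy-1-methoxy-3-methylnaphthalene-2-carboxylate F2. Amine-catalysed ortho-bromination (NBS, catalytic iPr2NH, CH2Cl2, 0 °C) should deliver methyl 7-bromo-8-hydroxy-1-methoxy-3-methylnaphthalene-2-carboxylate F3. Miyaura borylation of half of this material with bis(pinacolato)diboron (PdCl2(dppf), KOAc, dioxane) would give methyl 8-hydroxy-1-methoxy-3-methyl-7-(4,4,5,5-tetramethyl-1,3,2-dioxaborolan-2-yl)naphthalene-2-carboxylate F4. Suzuki–Miyaura coupling of F4 with the remaining F3 (aqueous K3PO4 added to the same flask) would form C7–C7' and give 13.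

Step 5. What may go wrong: erosion of Z selectivity with the aromatic aldehyde, and arrest after the first olefination when the half-reacted ylide is quenched or precipitates. Fallback (sets out from 5, returns at 9): the polarity is reversed and the geometry is corrected photochemically. PPh3 in toluene at reflux should convert 5 into {[3-methoxy-2,4-bis(methoxycarbonyl)-5-methylphenyl]methyl}(triphenyl)phosphonium bromide F5. Butanedial F6 is freed from 2,5-dimethoxytetrahydrofuran with dilute aqueous acid. The two-fold Wittig reaction of the semi-stabilized ylide of F5 (NaN(SiMe3)2, THF, −78 °C to rt) with F6 is expected to give 9 mixed with tetramethyl 4,4'-[(1E,5E)-hexa-1,5-diene-1,6-diyl]bis(2-methoxy-6-methylbenzene-1,3-dicarboxylate) F7 and tetramethyl 4,4'-[(1E,5Z)-hexa-1,5-diene-1,6-diyl]bis(2-methoxy-6-methylbenzene-1,3-dicarboxylate) F8. Irradiation of the mixture with blue light in the presence of fac-Ir(ppy)3 should then convert F7 and F8 into 9, because in this triplet energy transfer the twisted Z styrene is the poorer acceptor and accumulates.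

Step 8. What may go wrong: carboxylate-directed displacement of the neighbouring C1 methoxy group by methyllithium (nucleophilic aromatic substitution) in competition with addition to the hindered carboxylate, and incomplete addition within the sparingly soluble tetralithium salt. Fallback (sets out from 14, returns at 17): the order of the last two operations is reversed so that no leaving group flanks the carboxylate. BBr3 in CH2Cl2 should convert 14 into 1,1',8,8'-tetrahydroxy-3,3'-dimethyl-7,7'-binaphthalene-2,2'-dicarboxylic acid F9. Excess MeLi in THF, by the known conversion of ortho-hydroxy aryl carboxylic acids into ortho-hydroxyaryl methyl ketones, would then give 17 directly.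

Further compounds
F1 | step 6 | dimethyl 2-methoxy-6-methyl-4-(prop-2-en-1-yl)benzene-1,3-dicarboxylate | COC(=O)c1c(C)cc(CC=C)c(C(=O)OC)c1OC
F2 | step 6 | methyl 8-hydroxy-1-methoxy-3-methylnaphthalene-2-carboxylate | COC(=O)c1c(C)cc2cccc(O)c2c1OC
F3 | step 6 | methyl 7-bromo-8-hydroxy-1-methoxy-3-methylnaphthalene-2-carboxylate | COC(=O)c1c(C)cc2ccc(Br)c(O)c2c1OC
F4 | step 6 | methyl 8-hydroxy-1-methoxy-3-methyl-7-(4,4,5,5-tetramethyl-1,3,2-dioxaborolan-2-yl)naphthalene-2-carboxylate | COC(=O)c1c(C)cc2ccc(B3OC(C)(C)C(C)(C)O3)c(O)c2c1OC
F5 | step 5 | {[3-methoxy-2,4-bis(methoxycarbonyl)-5-methylphenyl]methyl}(triphenyl)phosphonium bromide | COC(=O)c1c(C)cc(C[P+](c2ccccc2)(c2ccccc2)c2ccccc2)c(C(=O)OC)c1OC.[Br-]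
F6 | step 5 | butanedial | O=CCCC=O
F7 | step 5 | tetramethyl 4,4'-[(1E,5E)-hexa-1,5-diene-1,6-diyl]bis(2-methoxy-6-methylbenzene-1,3-dicarboxylate) | COC(=O)c1c(C)cc(/C=C/CC/C=C/c2cc(C)c(C(=O)OC)c(OC)c2C(=O)OC)c(C(=O)OC)c1OC
F8 | step 5 | tetramethyl 4,4'-[(1E,5Z)-hexa-1,5-diene-1,6-diyl]bis(2-methoxy-6-methylbenzene-1,3-dicarboxylate) | COC(=O)c1c(C)cc(/C=C/CC/C=C\c2cc(C)c(C(=O)OC)c(OC)c2C(=O)OC)c(C(=O)OC)c1OC
F9 | step 8 | 1,1',8,8'-tetrahydroxy-3,3'-dimethyl-7,7'-binaphthalene-2,2'-dicarboxylic acid | OC(=O)c1c(C)cc2ccc(-c3ccc4cc(C)c(C(=O)O)c(O)c4c3O)c(O)c2c1O
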